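**Plan**

- Cuts, in retrosynthetic order: the two aryl MOM ethers; the side-chain C5–C6 bond (sp3–sp2; alkylzinc plus E-alkenyl iodide carrying the 4-methylfuran); the aryl–C(=O) bond (aryllithium plus aldehyde, then oxidation); the two C=C bonds that end the vinyl group and the CH2–CHO arm at the quaternary carbon.
- Enabling feature: the quaternary carbon, the vinyl CH and the CH2 next to the ketone are the three carbons of a 3,3-disubstituted cycloprop-1-ene ring. Ring carbons C1 and C2 become the vinyl CH and, as an enol ether CH, the CH2 of the keto arm; ring carbon C3 already carries the methyl group and the two-carbon stub of the long chain.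
- Forward order: 3-methylbut-3-en-1-ol to the cyclopropene (the only ring made, then opened); ring-opening cross-metathesis with butyl vinyl ether; aldehyde; aryl ketone; primary iodide; coupling with the furyl alkenyl iodide (three steps from 3-methylfuran); release of the phenols. Benzene and furan rings are bought.
- Stereochemistry: the single stereocentre (R, quaternary) is set in the ring opening by the chiral ruthenium carbene, which chooses between the two enantiotopic ring alkene carbons. The E trisubstituted alkene comes from syn carboalumination of a terminal alkyne and is carried through the coupling with retention.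

Key step: step 5

Assumption: the sense of induction for a methyl/primary-alkyl cyclopropene cannot be predicted with certainty, so the antipode of the ligand L* that delivers the (3S)-configured ring-opened diene is the one used; both antipodes are accessible.

**Route**

Step 1
Reactants: 1 3-methylbut-3-en-1-ol
Product: 2 triisopropyl[(3-methylbut-3-en-1-yl)oxy]silane
Conditions: TIPSCl, imidazole, DMF, rt
Reagents that add atoms: triisopropylsilyl chloride, CC(C)[Si](Cl)(C(C)C)C(C)C
Why: Imidazole-promoted silylation of a primary alcohol; the bulky silyl ether should survive the basic, organometallic and dilute-acid steps up to step 10 and makes one C3 substituent of the later cyclopropene much larger than methyl.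

Step 2
Reactants: 2 triisopropyl[(3-methylbut-3-en-1-yl)oxy]silane; 3 bromoform
Product: 5 [2-(2,2-dibromo-1-methylcyclopropyl)ethoxy]triisopropylsilane (racemic), via dibromocarbene 4 (not isolated)
Conditions: KOtBu, hexane, 0 °C → rt
Reagents that add atoms: none
Why: α-Elimination of bromoform gives dibromocarbene, which adds in a [2+1] cycloaddition to the electron-rich 1,1-disubstituted alkene; the quaternary ring carbon forms as a racemate, which is harmless because it becomes the prochiral C3 of the cyclopropene.

Step 3
Reactants: 5 [2-(2,2-dibromo-1-methylcyclopropyl)ethoxy]triisopropylsilane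
Product: 6 [2-(2-bromo-1-methylcyclopropyl)ethoxy]triisopropylsilane (racemic; both diastereomers)
Conditions: EtMgBr (1.3 equiv), Ti(OiPr)4 (5 mol %), Et2O, rt
Reagents that add atoms: none
Why: Titanium-catalysed hydrodebromination of a gem-dibromocyclopropane, in which the ethyl group supplies the hydride and leaves as ethene, should stop at the monobromide; the bromide configuration is irrelevant because both epimers eliminate in step 4.

Step 4
Reactants: 6 [2-(2-bromo-1-methylcyclopropyl)ethoxy]triisopropylsilane
Product: 7 3-methyl-3-[2-(triisopropylsilyloxy)ethyl]cycloprop-1-ene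
Conditions: KOtBu, DMSO, rt
Reagents that add atoms: none
Why: Base-induced 1,2-dehydrobromination gives the cyclopropene, and since ring carbon C3 is quaternary there is no ring allylic hydrogen through which the strained alkene could isomerise to a methylenecyclopropane.

Step 5
Reactants: 7 3-methyl-3-[2-(triisopropylsilyloxy)ethyl]cycloprop-1-ene; 8 butyl vinyl ether
Product: 9 (1Z,3S)-1-butoxy-3-methyl-3-[2-(triisopropylsilyloxy)ethyl]penta-1,4-diene
Conditions: Ru(=CH-C6H4-2-OiPr)(I)(L*) (5 mol %; iodide complex, L* = enantiopure bidentate N-heterocyclic carbene aryloxide), 8 (10 equiv), THF, 22 °C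
Reagents that add atoms: none
Why: The ruthenium butoxycarbene formed from the precatalyst and 8 adds across the strained ring alkene of 7 in a [2+2] sense, and cycloreversion of the ruthenacyclobutane opens the three-membered ring to an alkylidene that already carries the enol ether; a second molecule of 8 caps this alkylidene as the vinyl group and returns the butoxycarbene. The closest known reaction type is the catalytic enantioselective ring-opening cross-metathesis of 3,3-disubstituted cyclopropenes with enol ethers under stereogenic-at-ruthenium iodide carbenes, a methyl/primary-alkyl pair at C3 being a less tested substitution pattern. No ring is closed; the cyclopropene ring is opened and two C=C bonds are formed. The quaternary stereocentre is set by the chiral carbene aryloxide ligand, which decides which of the two enantiotopic ring alkene carbons bonds to ruthenium and therefore which becomes the vinyl CH and which the enol ether CH, without any bond being made to the stereocentre itself. The step needs enantiotopic-group selectivity between methyl and the silyloxyethyl arm, which the large triisopropylsilyl ether is meant to sharpen, and cross-metathesis in preference to oligomerisation, which ring strain, the excess of 8 and the quaternary carbon flanking both new alkenes should secure. The enol ether is expected mainly as the Z isomer, but its geometry is of no consequence because step 6 removes it.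

Step 6
Reactants: 9 (1Z,3S)-1-butoxy-3-methyl-3-[2-(triisopropylsilyloxy)ethyl]penta-1,4-diene
Product: 10 (3R)-3-methyl-3-[2-(triisopropylsilyloxy)ethyl]pent-4-enal
Conditions: HCl (1 M aq.), THF, rt
Reagents that add atoms: water, O
Why: Acid-catalysed enol ether hydrolysis (C-protonation, hydration of the oxocarbenium ion, loss of butanol) unveils the CH2–CHO arm, while the triisopropylsilyl ether and the vinyl group tolerate dilute acid and the stereocentre is untouched (the descriptor changes from S to R only through the priority rules).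

Step 7
Reactants: 11 4-bromoresorcinol
Product: 12 1-bromo-2,4-bis(methoxymethoxy)benzene
Conditions: NaH, MOMCl, DMF, 0 °C → rt
Reagents that add atoms: chloromethyl methyl ether, COCCl
Why: Williamson-type O-alkylation of both phenoxides; MOM ethers tolerate aryllithium chemistry, stabilise the ortho-lithio species by chelation, cannot undergo oxygen-to-carbon silyl migration as ortho silyl ethers would, and survive the fluoride of step 10.

Step 8
Reactants: 10 (3R)-3-methyl-3-[2-(triisopropylsilyloxy)ethyl]pent-4-enal; 12 1-bromo-2,4-bis(methoxymethoxy)benzene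
Product: 14 (3R)-1-[2,4-bis(methoxymethoxy)phenyl]-3-methyl-3-[2-(triisopropylsilyloxy)ethyl]pent-4-en-1-ol (both C1 epimers), via 2,4-bis(methoxymethoxy)phenyllithium 13 (not isolated)
Conditions: 12, n-BuLi, THF, −78 °C; then 10, −78 °C; NH4Cl (aq.)
Reagents that add atoms: none
Why: Bromine–lithium exchange gives the aryllithium, which adds 1,2 to the aldehyde at low temperature; the new carbinol centre forms without control and is removed by the oxidation in step 9.

Step 9
Reactants: 14 (3R)-1-[2,4-bis(methoxymethoxy)phenyl]-3-methyl-3-[2-(triisopropylsilyloxy)ethyl]pent-4-en-1-ol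
Product: 15 (3R)-1-[2,4-bis(methoxymethoxy)phenyl]-3-methyl-3-[2-(triisopropylsilyloxy)ethyl]pent-4-en-1-one
Conditions: Dess–Martin periodinane, NaHCO3, CH2Cl2, rt
Reagents that add atoms: none
Why: Dess–Martin oxidation of the benzylic secondary alcohol to the aryl ketone under buffered conditions that leave the MOM ethers, the silyl ether and the vinyl group alone.

Step 10
Reactants: 15 (3R)-1-[2,4-bis(methoxymethoxy)phenyl]-3-methyl-3-[2-(triisopropylsilyloxy)ethyl]pent-4-en-1-one
Product: 16 (3R)-1-[2,4-bis(methoxymethoxy)phenyl]-3-(2-hydroxyethyl)-3-methylpent-4-en-1-one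
Conditions: TBAF, THF, 0 °C → rt
Reagents that add atoms: none
Why: Fluoride cleavage of the silyl ether, driven by Si–F bond formation, frees the primary alcohol; MOM ethers and the ketone are inert to TBAF.

Step 11
Reactants: 16 (3R)-1-[2,4-bis(methoxymethoxy)phenyl]-3-(2-hydroxyethyl)-3-methylpent-4-en-1-one
Product: 17 (3S)-1-[2,4-bis(methoxymethoxy)phenyl]-3-(2-iodoethyl)-3-methylpent-4-en-1-one
Conditions: I2, PPh3, imidazole, CH2Cl2, 0 °C → rt
Reagents that add atoms: iodine, II
Why: Appel-type iodination, in which iodide displaces the alkoxyphosphonium ion of the primary alcohol in an SN2 step under imidazole buffering that protects the MOM ethers; the stereocentre is not involved (the descriptor becomes S only because the iodoethyl arm gains priority).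

Step 12
Reactants: 18 3-methylfuran; 19 3-bromo-1-(trimethylsilyl)prop-1-yne
Product: 21 trimethyl[3-(4-methylfuran-2-yl)prop-1-yn-1-yl]silane, via (4-methylfuran-2-yl)lithium 20 (not isolated)
Conditions: t-BuLi, THF, −78 → −20 °C; then CuI (10 mol %), 19, −78 °C → rt
Reagents that add atoms: none
Why: α-Lithiation of the furan with a bulky alkyllithium is expected to favour the position remote from the methyl group, and copper-catalysed SN2 alkylation with the silyl-capped propargyl bromide (the silyl group suppressing allene formation) gives the 2,4-disubstituted furan; any 2,3-disubstituted regioisomer is separated at this stage.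

Step 13
Reactants: 21 trimethyl[3-(4-methylfuran-2-yl)prop-1-yn-1-yl]silane
Product: 22 4-methyl-2-(prop-2-yn-1-yl)furan
Conditions: K2CO3 (cat.), MeOH, 0 °C → rt
Reagents that add atoms: none
Why: Carbonate-catalysed methanolysis of the alkynyl C–Si bond; short exposure at low temperature should avoid propargyl-to-allene isomerisation of the doubly activated CH2 group.

Step 14
Reactants: 22 4-methyl-2-(prop-2-yn-1-yl)furan
Product: 24 2-[(2E)-3-iodo-2-methylprop-2-en-1-yl]-4-methylfuran, via (E)-alkenyldimethylalane 23 (not isolated)
Conditions: AlMe3, Cp2ZrCl2 (cat.), CH2Cl2, 0 °C → rt; then I2, THF, −30 → 0 °C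
Reagents that add atoms: trimethylaluminium, C[Al](C)C; iodine, II
Why: Zirconium-catalysed carboalumination (Negishi carboalumination) adds methyl and aluminium syn across the terminal alkyne with methyl on the internal carbon, and iodinolysis of the C–Al bond with retention gives the E alkenyl iodide, which fixes the alkene geometry of the target.

Step 15
Reactants: 17 (3S)-1-[2,4-bis(methoxymethoxy)phenyl]-3-(2-iodoethyl)-3-methylpent-4-en-1-one; 24 2-[(2E)-3-iodo-2-methylprop-2-en-1-yl]-4-methylfuran
Product: 26 (3R,6E)-1-[2,4-bis(methoxymethoxy)phenyl]-3-ethenyl-3,7-dimethyl-8-(4-methylfuran-2-yl)oct-6-en-1-one, via alkylzinc iodide 25 (not isolated)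
Conditions: 17, Zn dust (activated with BrCH2CH2Br and Me3SiCl), LiCl, THF, 40 °C; then 24, PdCl2(dppf) (5 mol %), THF, rt → 45 °C
Reagents that add atoms: none
Why: Negishi coupling, in which zinc inserts into the primary C–I bond to give an alkylzinc iodide that tolerates the aryl ketone, and palladium-catalysed sp3–sp2 coupling with the alkenyl iodide proceeds with retention of the E geometry, the bidentate phosphine disfavouring β-hydride elimination.

Step 16
Reactants: 26 (3R,6E)-1-[2,4-bis(methoxymethoxy)phenyl]-3-ethenyl-3,7-dimethyl-8-(4-methylfuran-2-yl)oct-6-en-1-one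
Product: 27 (3R,6E)-1-(2,4-dihydroxyphenyl)-3-ethenyl-3,7-dimethyl-8-(4-methylfuran-2-yl)oct-6-en-1-one (CNP0249327.1)
Conditions: HCl (ca. 0.5 M) in MeOH, 0 °C → rt
Reagents that add atoms: none
Why: Acid-catalysed transacetalisation of both MOM ethers to dimethoxymethane frees the phenols, the ortho ether activated by the neighbouring carbonyl going first; dilute anhydrous acid at or below room temperature is chosen as the mildest medium that still cleaves the para ether in the presence of the alkylfuran and the skipped alkene.

**Compound list**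

1 | 3-methylbut-3-en-1-ol | C=C(C)CCO | starting material
2 | triisopropyl[(3-methylbut-3-en-1-yl)oxy]silane | C=C(C)CCO[Si](C(C)C)(C(C)C)C(C)C | intermediate
3 | bromoform | BrC(Br)Br | starting material
4 | dibromocarbene (not isolated) | Br[C]Br | intermediate
5 | [2-(2,2-dibromo-1-methylcyclopropyl)ethoxy]triisopropylsilane (racemic) | CC1(CCO[Si](C(C)C)(C(C)C)C(C)C)CC1(Br)Br | intermediate
6 | [2-(2-bromo-1-methylcyclopropyl)ethoxy]triisopropylsilane (racemic; both diastereomers) | CC1(CCO[Si](C(C)C)(C(C)C)C(C)C)CC1Br | intermediate
7 | 3-methyl-3-[2-(triisopropylsilyloxy)ethyl]cycloprop-1-ene | CC1(CCO[Si](C(C)C)(C(C)C)C(C)C)C=C1 | intermediate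
8 | butyl vinyl ether | C=COCCCC | starting material
9 | (1Z,3S)-1-butoxy-3-methyl-3-[2-(triisopropylsilyloxy)ethyl]penta-1,4-diene | C=C[C@](C)(CCO[Si](C(C)C)(C(C)C)C(C)C)/C=C\OCCCC | intermediate
10 | (3R)-3-methyl-3-[2-(triisopropylsilyloxy)ethyl]pent-4-enal | C=C[C@](C)(CCO[Si](C(C)C)(C(C)C)C(C)C)CC=O | intermediate
11 | 4-bromoresorcinol (4-bromobenzene-1,3-diol) | Oc1ccc(Br)c(O)c1 | starting material
12 | 1-bromo-2,4-bis(methoxymethoxy)benzene | COCOc1ccc(Br)c(OCOC)c1 | intermediate
13 | [2,4-bis(methoxymethoxy)phenyl]lithium (not isolated) | [Li]c1ccc(OCOC)cc1OCOC | intermediate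
14 | (3R)-1-[2,4-bis(methoxymethoxy)phenyl]-3-methyl-3-[2-(triisopropylsilyloxy)ethyl]pent-4-en-1-ol (both C1 epimers) | C=C[C@](C)(CCO[Si](C(C)C)(C(C)C)C(C)C)CC(O)c1ccc(OCOC)cc1OCOC | intermediate
15 | (3R)-1-[2,4-bis(methoxymethoxy)phenyl]-3-methyl-3-[2-(triisopropylsilyloxy)ethyl]pent-4-en-1-one | C=C[C@](C)(CCO[Si](C(C)C)(C(C)C)C(C)C)CC(=O)c1ccc(OCOC)cc1OCOC | intermediate
16 | (3R)-1-[2,4-bis(methoxymethoxy)phenyl]-3-(2-hydroxyethyl)-3-methylpent-4-en-1-one | C=C[C@](C)(CCO)CC(=O)c1ccc(OCOC)cc1OCOC | intermediate
17 | (3S)-1-[2,4-bis(methoxymethoxy)phenyl]-3-(2-iodoethyl)-3-methylpent-4-en-1-one | C=C[C@](C)(CCI)CC(=O)c1ccc(OCOC)cc1OCOC | intermediate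
18 | 3-methylfuran | Cc1ccoc1 | starting material
19 | 3-bromo-1-(trimethylsilyl)prop-1-yne | C[Si](C)(C)C#CCBr | starting material
20 | (4-methylfuran-2-yl)lithium (not isolated) | [Li]c1cc(C)co1 | intermediate
21 | trimethyl[3-(4-methylfuran-2-yl)prop-1-yn-1-yl]silane | Cc1coc(CC#C[Si](C)(C)C)c1 | intermediate
22 | 4-methyl-2-(prop-2-yn-1-yl)furan | Cc1coc(CC#C)c1 | intermediate
23 | dimethyl[(1E)-2-methyl-3-(4-methylfuran-2-yl)prop-1-en-1-yl]alane (not isolated) | C[Al](C)/C=C(\C)Cc1cc(C)co1 | intermediate
24 | 2-[(2E)-3-iodo-2-methylprop-2-en-1-yl]-4-methylfuran | I/C=C(\C)Cc1cc(C)co1 | intermediate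
25 | {(3S)-5-[2,4-bis(methoxymethoxy)phenyl]-3-ethenyl-3-methyl-5-oxopentyl}(iodo)zinc (not isolated) | C=C[C@](C)(CC[Zn]I)CC(=O)c1ccc(OCOC)cc1OCOC | intermediate
26 | (3R,6E)-1-[2,4-bis(methoxymethoxy)phenyl]-3-ethenyl-3,7-dimethyl-8-(4-methylfuran-2-yl)oct-6-en-1-one | C=C[C@](C)(CC/C=C(\C)Cc1cc(C)co1)CC(=O)c1ccc(OCOC)cc1OCOC | intermediate
27 | (3R,6E)-1-(2,4-dihydroxyphenyl)-3-ethenyl-3,7-dimethyl-8-(4-methylfuran-2-yl)oct-6-en-1-one | C=C[C@](C)(CC/C=C(\C)Cc1cc(C)co1)CC(=O)c1ccc(O)cc1O | target

**Step count**

Total: 16 steps. Longest linear sequence: 12 steps (steps 1–6, 8–11, 15 and 16); steps 7 and 12–14 prepare the two coupling partners.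

**Steps most likely to fail**

1. Step 5. The chiral ligand sphere may discriminate poorly between the two enantiotopic ring alkene carbons when C3 carries methyl and a primary alkyl chain, or oligomerisation of the cyclopropene may outrun the cross step. The fallback sets the same stereocentre by auxiliary-controlled conjugate addition to a geometrically defined alkene, which does not depend on telling methyl from a CH2 group in a symmetric ring. It sets out from 2 and returns at 10. Ozonolysis of 2 (O3, CH2Cl2, −78 °C; Me2S) should give 4-(triisopropylsilyloxy)butan-2-one F1. Horner–Wadsworth–Emmons olefination with diethyl {2-oxo-2-[(4S)-2-oxo-4-phenyl-1,3-oxazolidin-3-yl]ethyl}phosphonate (NaH, THF), with removal of the Z isomer, should give (4S)-3-[(2E)-3-methyl-5-(triisopropylsilyloxy)pent-2-enoyl]-4-phenyl-1,3-oxazolidin-2-one F2. Addition of the vinyl cuprate from CH2=CHMgBr and CuBr·SMe2 to the chelated s-cis imide, on the face away from the phenyl group, is expected to give (4S)-3-{(3R)-3-methyl-3-[2-(triisopropylsilyloxy)ethyl]pent-4-enoyl}-4-phenyl-1,3-oxazolidin-2-one F3. LiBH4 reduction releases the auxiliary and gives (3S)-3-methyl-3-[2-(triisopropylsilyloxy)ethyl]pent-4-en-1-ol F4, and Dess–Martin oxidation returns aldehyde 10.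

2. Step 15. Zinc insertion next to an aryl ketone may be accompanied by protonation of the C–Zn bond or intramolecular attack on the carbonyl, and β-hydride elimination at palladium may compete with reductive elimination. The fallback reverses the polarity of the coupling, so that the ketone-bearing fragment is never metalated. It sets out from 24 and returns at 26. Iodine–lithium exchange on 24 (t-BuLi, 2 equiv, Et2O, −78 °C) gives [(1E)-2-methyl-3-(4-methylfuran-2-yl)prop-1-en-1-yl]lithium F5. ZnCl2 converts it into chloro[(1E)-2-methyl-3-(4-methylfuran-2-yl)prop-1-en-1-yl]zinc F6. F6 is coupled with the primary alkyl iodide 17 in an alkyl-electrophile Negishi coupling (Pd2(dba)3, tricyclopentylphosphine, N-methylimidazole, THF/NMP, 80 °C) to give 26.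

3. Step 16. While the slower para MOM ether is being cleaved, acid may open or oligomerise the electron-rich furan or move the skipped alkene into conjugation with it. The fallback frees the phenols before the furan enters and carries them through the coupling as base-labile esters. It sets out from 17 and returns at 27. HCl in MeOH converts 17 into (3S)-1-(2,4-dihydroxyphenyl)-3-(2-iodoethyl)-3-methylpent-4-en-1-one F7. Ac2O and pyridine give 4-[(3S)-3-(2-iodoethyl)-3-methylpent-4-enoyl]-1,3-phenylene diacetate F8. Zinc insertion (Zn, LiCl, THF) gives {(3S)-5-(2,4-diacetoxyphenyl)-3-ethenyl-3-methyl-5-oxopentyl}(iodo)zinc F9. Coupling with 24 under PdCl2(dppf) gives 4-[(3R,6E)-3-ethenyl-3,7-dimethyl-8-(4-methylfuran-2-yl)oct-6-enoyl]-1,3-phenylene diacetate F10. K2CO3 in MeOH at 0 °C removes both acetates to give 27 without any acid.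

Further compounds
F1 | step 5 | 4-(triisopropylsilyloxy)butan-2-one | CC(=O)CCO[Si](C(C)C)(C(C)C)C(C)C
F2 | step 5 | (4S)-3-[(2E)-3-methyl-5-(triisopropylsilyloxy)pent-2-enoyl]-4-phenyl-1,3-oxazolidin-2-one | C/C(CCO[Si](C(C)C)(C(C)C)C(C)C)=C\C(=O)N1[C@@H](c2ccccc2)COC1=O
F3 | step 5 | (4S)-3-{(3R)-3-methyl-3-[2-(triisopropylsilyloxy)ethyl]pent-4-enoyl}-4-phenyl-1,3-oxazolidin-2-one | C=C[C@](C)(CCO[Si](C(C)C)(C(C)C)C(C)C)CC(=O)N1[C@@H](c2ccccc2)COC1=O
F4 | step 5 | (3S)-3-methyl-3-[2-(triisopropylsilyloxy)ethyl]pent-4-en-1-ol | C=C[C@](C)(CCO[Si](C(C)C)(C(C)C)C(C)C)CCO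
F5 | step 15 | [(1E)-2-methyl-3-(4-methylfuran-2-yl)prop-1-en-1-yl]lithium | [Li]/C=C(\C)Cc1cc(C)co1
F6 | step 15 | chloro[(1E)-2-methyl-3-(4-methylfuran-2-yl)prop-1-en-1-yl]zinc | Cl[Zn]/C=C(\C)Cc1cc(C)co1
F7 | step 16 | (3S)-1-(2,4-dihydroxyphenyl)-3-(2-iodoethyl)-3-methylpent-4-en-1-one | C=C[C@](C)(CCI)CC(=O)c1ccc(O)cc1O
F8 | step 16 | 4-[(3S)-3-(2-iodoethyl)-3-methylpent-4-enoyl]-1,3-phenylene diacetate | C=C[C@](C)(CCI)CC(=O)c1ccc(OC(C)=O)cc1OC(C)=O
F9 | step 16 | {(3S)-5-(2,4-diacetoxyphenyl)-3-ethenyl-3-methyl-5-oxopentyl}(iodo)zinc | C=C[C@](C)(CC[Zn]I)CC(=O)c1ccc(OC(C)=O)cc1OC(C)=O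
F10 | step 16 | 4-[(3R,6E)-3-ethenyl-3,7-dimethyl-8-(4-methylfuran-2-yl)oct-6-enoyl]-1,3-phenylene diacetate | C=C[C@](C)(CC/C=C(\C)Cc1cc(C)co1)CC(=O)c1ccc(OC(C)=O)cc1OC(C)=O
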